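Which flask ends richer in intermediate, hot Saturday's with much second reagent or cool Sunday's with little, is reckoned here from two shares: the substrate converted but not found as intermediate, and the substrate still unconverted when time is up.

common to all: substrate 0.16 M
- zeta: partner 0.40 M; second reagent 0.26 M; temperature 30 °C; run made earlier
- beta: partner 0.40 M; second reagent 0.89 M; temperature 52 °C; run made earlier
- Saturday's: partner 0.400 M; second reagent 1.00 M; temperature 60 °C; time 60 min
- Sunday's: partner 0.400 M; second reagent 0.320 M; temperature 20 °C; time 30 min

| run | time / min | intermediate / % | target / % |
|---|---|---|---|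
| zeta | 1.00 | 17.8 | 1.2 |
| zeta | 2.50 | 32.5 | 4.0 |
| zeta | 6.00 | 57.3 | 4.6 |
| zeta | 12.0 | 74.8 | 3.7 |
| beta | 0.500 | 30.1 | 5.3 |
| beta | 1.50 | 59.9 | 4.0 |
| beta | 3.00 | 72.5 | 2.6 |
| beta | 4.00 | 77.5 | 5.2 |

(readings scatter by 1 percentage point)



- the flask that ends with the higher amount of intermediate, in percent of the substrate charged, or "neither" when 2 percentage points or less lies between them (Saturday's / Sunday's / neither)
- final intermediate, as a percentage of the substrate charged, in Saturday's
- final intermediate, as a percentage of the substrate charged, in Sunday's

In the first instants of the earlier runs target appears and then stops climbing: zeta reads 4.0 % at 2.50 min and 3.7 % at 12.0 min. The reckoning here therefore treats the second reagent's work as a short burst, taken as over, and follows the substrate it leaves free.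

For the middle of the run, the first readings of intermediate plus target give an initial pseudo-first-order constant for the partner step: 0.211 /min in zeta and 0.874 /min in beta. With partner charged at 2.50 times the substrate and thinning as it is used, these constants leave an unconverted share of 0.144 at zeta's last reading and 0.0775 at beta's.

Dividing the last intermediate by the converted share gives a ceiling for each run. The shortfall of that ceiling per molar of second reagent charged, here called the toll, reads 0.484 /M in zeta and 0.180 /M in beta, so it reads smaller in beta, the hotter run, which also carries more second reagent.

Assumed to follow temperature and carried exponentially along it, the reckoning gives Sunday's flask a constant of 0.110 /min and a toll of 0.760 /M. Its ceiling is then 0.757, its unconverted share 0.0870, and its intermediate 69.1 %. Saturday's flask gets a toll of 0.125 /M and a constant of 1.47 /min, whose half-life is far shorter than its time, so its intermediate reckons at its ceiling, 87.5 %, more than the reckoning gives Sunday's flask.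

The forecast differs: Sunday's ahead, with 76 % (68 % to 83 %) against 70 % (52 % to 80 %) for Saturday's, on the ground that “Saturday reaches its plateau, probably lowered by heat and some drain”.

The flasks give Saturday's ahead, with 83.0 % against 66.0 % for Sunday's.

    second reagent + target → over-reaction product (k = 0.00500 /M/s, Ea = 71.0 kJ/mol)
    second reagent + intermediate → target (k = 0.00740 /M/s, Ea = 53.0 kJ/mol)
    second reagent → decomposed reagent (k = 0.00300 /s, Ea = 81.0 kJ/mol)
    substrate + partner → intermediate (k = 0.00450 /M/s, Ea = 58.0 kJ/mol)
    substrate + second reagent → side product (k = 0.00180 /M/s, Ea = 49.0 kJ/mol)
    target ⇌ isomer of the product (K = 0.790, k = 5.50 × 10⁻⁴ /s, Ea = 79.0 kJ/mol, ΔH = −6.00 kJ/mol)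
    (constants at 20 °C)

Sunday's flask still holds 7.2 % of its substrate at 30 min, and after 300 min its intermediate stands at 73.2 %, a toll of 0.838 /M. Saturday's 83.0 % is a toll of 0.170 /M. The same flask as Sunday's at 35 °C reckons at a toll of 0.387 /M and a ceiling of 87.6 %. That flask holds 0.0891 % of substrate at 30 min and ends with 84.6 % intermediate.

The data were generated by integration with constants of no real substance; noise was put on by code.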